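**Retrosynthetic overview**
1. 14 ⇐ aldehyde 13 (Takai bromo-olefination) ⇐ ester 12 ⇐ alkenyl bromide 11 (hydrogen-atom-transfer hydrogenation sets the C–Br centre) ⇐ bromodiene 9 (face-selective epoxidation, then double-inversion deoxydichlorination gives the cis-dichloride).
2. 9 ⇐ enone 8 ⇐ nitro enone 7: the ring ketone becomes the C–Br carbon, and the nitro group is a traceless activator removed by radical denitration.
3. Key disconnection of 7: the CH2–C(quaternary) bond and the CH–C(Me)(NO2) bond (in 14: CH2–C(Me)(bromovinyl) and CHCl–C(Me)Cl). This is a catalytic asymmetric formal [4+2] (Michael / Michael–elimination) of β-keto ester 5 (four ring carbons) with 2-nitropropene 2 (two ring carbons).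
4. Enabling feature: in the cyclohexane of 14 the CHBr carbon is the direct neighbour of the quaternary carbon, and the C(Me)Cl carbon stands 1,3 to it across the isolated ring CH2. Carried as C=O and as C–NO2, they make the quaternary carbon a 1,3-dicarbonyl nucleophile, the CHCl carbon the β-carbon of an alkoxy enone and the C(Me)Cl carbon a nitronate, so all four bond-forming atoms have matching polarity.
5. Ring order: the carbocycle is the only ring of the target and is closed in step 3; the epoxide of 10 is a temporary second ring (steps 6–7).

Key step: step 3

Remark on the chemistry: the cinchona pseudoenantiomer (cupreine or cupreidine series) that gives the (R)-configured quaternary carbon of 7 is to be fixed in a first run, and everything downstream is drawn for that enantiomer. 2-Nitropropene polymerises on storage and is therefore made fresh (step 1). Locants in names follow each compound's own numbering.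

Step 1
Reactants: 1 2-nitropropan-1-ol
Product: 2 2-nitropropene
Conditions: phthalic anhydride (1.3 equiv), 150–180 °C, 110 mmHg, product distilled out, kept cold and used at once
Reagents that add atoms: none
Why: Thermal dehydration of a β-nitro alcohol through its phthalate half-ester (elimination to the conjugated nitroalkene), the standard preparation of 2-nitropropene; no stereocentre is involved.

Step 2
Reactants: 3 methyl propionate; 4 (E)-3-ethoxyacryloyl chloride
Product: 5 methyl (E)-5-ethoxy-2-methyl-3-oxopent-4-enoate
Conditions: LDA (2.1 equiv), 3 (2.1 equiv), THF, −78 °C; then 4 (1.0 equiv), −78 → −40 °C; aq NH4Cl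
Reagents that add atoms: none
Why: Crossed Claisen C-acylation of the lithium enolate of 3 by the acid chloride 4 (the excess enolate deprotonates the more acidic β-keto ester as it forms, which prevents double acylation); the acyl chloride carbon is far more electrophilic than the vinylogous β-carbon, and C2 of 5 is configurationally labile and of no consequence.

Step 3
Reactants: 5 methyl (E)-5-ethoxy-2-methyl-3-oxopent-4-enoate; 2 2-nitropropene (1.5 equiv)
Product: 7 methyl (1R)-1,5-dimethyl-5-nitro-2-oxocyclohex-3-ene-1-carboxylate (both C5 epimers), via Michael adduct 6 (not isolated)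
Conditions: O-benzylcupreidine or O-benzylcupreine (6'-OH cinchona catalyst, 10 mol %), toluene, −20 °C; then DBU (20 mol %), 23 °C, same flask
Reagents that add atoms: none
Why: The bifunctional cinchona catalyst deprotonates the 1,3-dicarbonyl C–H of 5 and, holding the Z-enolate at its quinuclidinium and the nitroalkene at its phenol OH, delivers C2 of 5 to the CH2 terminus of 2 (first bond, quaternary stereocentre, gives 6); the secondary nitroalkane of 6 (pKa about 8) is then deprotonated and its nitronate carbon adds to the ethoxy-bearing enone carbon, after which ethoxide is expelled (second bond, conjugate addition–elimination). The closest known reaction type is the amine–thiourea or cinchona-catalysed tandem Michael/Michael annulation of γ,δ-unsaturated β-keto esters with nitroalkenes (an anionic formal [4+2] of the Deslongchamps kind), here ending in an E1cB step. The single ring closes in a 6-endo-trig conjugate addition with the ketone carbon inside the forming ring. The quaternary carbon is set by the catalyst (enolate face), as in the known additions of α-substituted β-keto esters to acceptors that carry no β-substituent, and because 5 is enolisable all of the racemic material passes through the same enolate; the nitro-bearing carbon forms as both epimers, which is harmless because it becomes sp2 in step 5. The step needs chemoselectivity (the enolate of 5 must attack 2 and not the vinylogous ester of a second molecule of 5) and regioselectivity in the closure; the first should follow from the far higher electrophilicity of the nitroalkene, the second from the ethoxy-substituted carbon being the only electrophilic position six atoms from the nitronate carbon while the quaternary carbon blocks aldol and enolisation alternatives.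

Step 4
Reactants: 7 methyl (1R)-1,5-dimethyl-5-nitro-2-oxocyclohex-3-ene-1-carboxylate
Product: 8 methyl (1R)-1,5-dimethyl-2-oxocyclohex-3-ene-1-carboxylate (both C5 epimers)
Conditions: Bu3SnH (1.3 equiv), AIBN (0.2 equiv), PhH, 80 °C; then DBU (10 mol %), 23 °C
Reagents that add atoms: none
Why: Ono-type radical denitration with tin hydride (cleavage of the tertiary, allylic C–NO2 bond), followed by base-mediated gathering of any deconjugated isomer into the conjugated enone; the C5 stereocentre is left uncontrolled on purpose because both epimers converge in step 5.

Step 5
Reactants: 8 methyl (1R)-1,5-dimethyl-2-oxocyclohex-3-ene-1-carboxylate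
Product: 9 methyl (1S)-2-bromo-1,5-dimethylcyclohexa-2,4-diene-1-carboxylate
Conditions: (PhO)3P (1.2 equiv), Br2 (1.2 equiv), CH2Cl2, −60 °C; then Et3N (1.4 equiv) and 8, −60 → 40 °C
Reagents that add atoms: bromine, BrBr
Why: Ketone to alkenyl bromide conversion with triphenyl phosphite dibromide and Et3N (bromophosphonium activation of the carbonyl oxygen, then loss of HBr), which on an enone whose α' carbon is quaternary can only deprotonate at the γ-carbon and so should give the linear 2-bromo-1,3-diene from both C5 epimers (analogous to the classical enone to 3-bromo-3,5-diene conversion of steroids); the quaternary centre is untouched and its descriptor changes from R to S only because C–Br now outranks the ester.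

Step 6
Reactants: 9 methyl (1S)-2-bromo-1,5-dimethylcyclohexa-2,4-diene-1-carboxylate
Product: 10 methyl (1S,4S,6R)-3-bromo-4,6-dimethyl-7-oxabicyclo[4.1.0]hept-2-ene-4-carboxylate (epoxide oxygen on the ring face opposite to the ester)
Conditions: mCPBA (1.1 equiv), NaHCO3, CH2Cl2, 0 °C
Reagents that add atoms: mCPBA, OOC(=O)c1cccc(Cl)c1
Why: Prilezhaev epoxidation, chemoselective for the electron-rich trisubstituted C4=C5 bond over the electron-poor bromoalkene; the ester on the quaternary carbon, larger than methyl, screens the upper face, so the oxygen should add to the face that carries the C1 methyl group and thereby set both epoxide carbons.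

Step 7
Reactants: 10 methyl (1S,4S,6R)-3-bromo-4,6-dimethyl-7-oxabicyclo[4.1.0]hept-2-ene-4-carboxylate
Product: 11 methyl (1S,4R,5S)-2-bromo-4,5-dichloro-1,5-dimethylcyclohex-2-ene-1-carboxylate
Conditions: Ph3PCl2 (1.5 equiv), CH2Cl2, 0 → 23 °C
Reagents that add atoms: dichlorotriphenylphosphorane, ClP(Cl)(c1ccccc1)(c1ccccc1)c1ccccc1
Why: Deoxydichlorination of an epoxide with dichlorotriphenylphosphorane (chloride opens the P-activated epoxide with inversion at the tertiary carbon, then displaces the oxyphosphonium group with inversion at the allylically activated secondary carbon), the known route from an epoxide to the syn-dichloride of the parent alkene; both chlorines should therefore end on the face opposite to the former oxygen, cis to the ester.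

Step 8
Reactants: 11 methyl (1S,4R,5S)-2-bromo-4,5-dichloro-1,5-dimethylcyclohex-2-ene-1-carboxylate
Product: 12 methyl (1S,2S,4R,5S)-2-bromo-4,5-dichloro-1,5-dimethylcyclohexane-1-carboxylate
Conditions: Co(acac)2 (0.25–1.0 equiv), t-BuOOH (1.0 equiv), Et3SiH (5 equiv), 1,4-cyclohexadiene (5 equiv), n-PrOH, 23 °C
Reagents that add atoms: none
Why: Cobalt-hydride hydrogen-atom-transfer hydrogenation of an alkenyl halide to the alkyl halide (the H atom adds to the CH terminus and the α-bromo radical takes the second H from cyclohexadiene) without C–halogen cleavage; in the chair fixed by the two equatorial methyl groups the hydrogen should be delivered axially, anti to the axial ester, which places bromine equatorial and cis to the ester.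

Step 9
Reactants: 12 methyl (1S,2S,4R,5S)-2-bromo-4,5-dichloro-1,5-dimethylcyclohexane-1-carboxylate
Product: 13 (1S,2S,4R,5S)-2-bromo-4,5-dichloro-1,5-dimethylcyclohexane-1-carbaldehyde
Conditions: DIBAL-H (1.2 equiv), CH2Cl2, −78 °C; Rochelle salt work-up
Reagents that add atoms: none
Why: Partial reduction of a hindered α-quaternary methyl ester with DIBAL-H at −78 °C (the tetrahedral aluminate should survive until work-up); alkyl halides are inert and the aldehyde has no α-hydrogen, so no stereocentre can be lost.

Step 10
Reactants: 13 (1S,2S,4R,5S)-2-bromo-4,5-dichloro-1,5-dimethylcyclohexane-1-carbaldehyde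
Product: 14 (1S,2S,4R,5S)-2-bromo-1-[(E)-2-bromoethenyl]-4,5-dichloro-1,5-dimethylcyclohexane
Conditions: CrBr3 (8 equiv), LiAlH4 (2 equiv), THF, 0 °C (gives CrBr2); then CHBr3 (2 equiv) and 13, 0 → 23 °C
Reagents that add atoms: bromoform, BrC(Br)Br
Why: Takai olefination (gem-dichromium carbenoid from bromoform), E-selective for α-branched aldehydes; CrBr2 is used in place of CrCl2 to exclude Br/Cl exchange in the vinyl halide, and unactivated alkyl chlorides and the neopentyl-type secondary bromide should not be reduced by the chromium reagent at this temperature.

**Compound list**
1 | 2-nitropropan-1-ol | CC(CO)[N+](=O)[O-] | starting material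
2 | 2-nitropropene | CC(=C)[N+](=O)[O-] | intermediate
3 | methyl propionate | CCC(=O)OC | starting material
4 | (E)-3-ethoxyacryloyl chloride | CCO/C=C/C(Cl)=O | starting material
5 | methyl (E)-5-ethoxy-2-methyl-3-oxopent-4-enoate (racemic, C2 labile) | CCO/C=C/C(=O)C(C)C(=O)OC | intermediate
6 | methyl (2R)-2-[(E)-3-ethoxyprop-2-enoyl]-2-methyl-4-nitropentanoate (both C4 epimers; not isolated) | CCO/C=C/C(=O)[C@@](C)(CC(C)[N+](=O)[O-])C(=O)OC | intermediate
7 | methyl (1R)-1,5-dimethyl-5-nitro-2-oxocyclohex-3-ene-1-carboxylate (both C5 epimers) | CC1(C[C@@](C)(C(=O)OC)C(=O)C=C1)[N+](=O)[O-] | intermediate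
8 | methyl (1R)-1,5-dimethyl-2-oxocyclohex-3-ene-1-carboxylate (both C5 epimers) | CC1C[C@@](C)(C(=O)OC)C(=O)C=C1 | intermediate
9 | methyl (1S)-2-bromo-1,5-dimethylcyclohexa-2,4-diene-1-carboxylate | CC1=CC=C(Br)[C@@](C)(C1)C(=O)OC | intermediate
10 | methyl (1S,4S,6R)-3-bromo-4,6-dimethyl-7-oxabicyclo[4.1.0]hept-2-ene-4-carboxylate (oxygen trans to the ester) | C[C@@]12C[C@@](C)(C(=O)OC)C(Br)=C[C@@H]1O2 | intermediate
11 | methyl (1S,4R,5S)-2-bromo-4,5-dichloro-1,5-dimethylcyclohex-2-ene-1-carboxylate (both Cl cis to the ester) | C[C@]1(Cl)C[C@@](C)(C(=O)OC)C(Br)=C[C@H]1Cl | intermediate
12 | methyl (1S,2S,4R,5S)-2-bromo-4,5-dichloro-1,5-dimethylcyclohexane-1-carboxylate | C[C@]1(Cl)C[C@@](C)(C(=O)OC)[C@@H](Br)C[C@H]1Cl | intermediate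
13 | (1S,2S,4R,5S)-2-bromo-4,5-dichloro-1,5-dimethylcyclohexane-1-carbaldehyde | C[C@]1(Cl)C[C@@](C)(C=O)[C@@H](Br)C[C@H]1Cl | intermediate
14 | (1S,2S,4R,5S)-2-bromo-1-[(E)-2-bromoethenyl]-4,5-dichloro-1,5-dimethylcyclohexane | C[C@]1(Cl)C[C@@](C)(/C=C/Br)[C@@H](Br)C[C@H]1Cl | target

**Step count and risks**
Total step count: 10. Longest linear sequence: 9 steps (3 → 14, steps 2–10).

Steps most likely to fail:

Step 3. What may go wrong: weak enantiofacial discrimination of the acyclic enolate toward an acceptor without a β-substituent, erosion of the quaternary centre by retro-Michael and re-addition of 6 once DBU is present, or a sluggish ring closure onto the vinylogous ester. Fallback: auxiliary control, with the two bonds made in separate operations; it sets out from 2 and comes back to the route at 7. Purchased methyl 2-methyl-3-oxobutanoate would be condensed with purchased (R)-1-phenylethylamine (TsOH cat., PhH, water removal) to the secondary enamino ester methyl (Z)-2-methyl-3-{[(1R)-1-phenylethyl]amino}but-2-enoate F1. Its d'Angelo–Pfau deracemising Michael addition to 2 (THF, 0 → 23 °C, then aq AcOH) should give, after hydrolysis of the imine, methyl (2R)-2-acetyl-2-methyl-4-nitropentanoate F2 with the quaternary carbon set by the auxiliary (the other amine enantiomer would be used if the sense proves opposite). Condensation of the acetyl group with DMF dimethyl acetal (PhMe, 90 °C) should give the enaminone methyl (2R)-2-[(E)-3-(dimethylamino)prop-2-enoyl]-2-methyl-4-nitropentanoate F3. DBU (MeCN, 50 °C) should then close the ring by the same nitronate addition–elimination, now expelling dimethylamine, to give 7.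

Step 7. What may go wrong: ionisation of the allylic C–O bond of the oxyphosphonium intermediate (SN1 or SN2' leakage, elimination), which would erode the double inversion. Fallback: direct catalytic syn-dichlorination of the alkene by selenium redox catalysis, which sets out from 9 and comes back at 11 without passing through 10. The conditions would be (PhSe)2 (5 mol %), BnEt3NCl, N-fluoropyridinium tetrafluoroborate, Me3SiCl, MeCN, 23 °C: anti chloroselenation on the less hindered lower face, then invertive displacement of the tetravalent selenium group by chloride. This makes no compound outside the list, F0.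

Step 6. What may go wrong: poor or inverted facial discrimination, because ester and methyl on the remote quaternary carbon differ only modestly in size. Fallback: reagent control in place of substrate control, a Shi asymmetric epoxidation, which sets out from 9 and comes back at 10. The fructose-derived ketone, or its enantiomer from L-sorbose, whichever is matched to the lower face, would be used with Oxone and K2CO3 in MeCN/dimethoxymethane–water at 0 °C; conjugated dienes are known to be mono-epoxidised at the more substituted double bond under these conditions. This makes no compound outside the list, F0.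

**Further compounds**
F1 | step 3 | methyl (Z)-2-methyl-3-{[(1R)-1-phenylethyl]amino}but-2-enoate | C/C(N[C@H](C)c1ccccc1)=C(C)/C(=O)OC
F2 | step 3 | methyl (2R)-2-acetyl-2-methyl-4-nitropentanoate (both C4 epimers) | CC(=O)[C@@](C)(CC(C)[N+](=O)[O-])C(=O)OC
F3 | step 3 | methyl (2R)-2-[(E)-3-(dimethylamino)prop-2-enoyl]-2-methyl-4-nitropentanoate (both C4 epimers) | CN(C)/C=C/C(=O)[C@@](C)(CC(C)[N+](=O)[O-])C(=O)OC
F0 | step 7 | none | none
F0 | step 6 | none | none
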